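3 questions stand open on 5 flasks that share substrate, temperature and time and differ in [free catalyst].

| setting | larch | birch | teal | red | green | amber | violet |
|---|---|---|---|---|---|---|---|
| substrate | 1.5 M | 1.5 M | 1.5 M | 1.5 M | 1.5 M | 1.5 M | 1.5 M |
| free catalyst | 48 mM | 380 mM | 150 mM | 80 mM | 300 mM | 40 mM | 250 mM |
| temperature | 95 °C | 110 °C | 110 °C | 110 °C | 110 °C | 110 °C | 110 °C |
| remark | run made earlier | run made earlier |  |  |  |  |  |
| time |  |  | 15 h | 15 h | 15 h | 15 h | 15 h |

| run | time / h | target / % | side product A / % |
|---|---|---|---|
| larch | 2.00 | 11 | 17 |
| larch | 5.00 | 9 | 29 |
| larch | 10.0 | 14 | 31 |
| larch | 15.0 | 12 | 35 |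
| larch | 20.0 | 13 | 32 |
| birch | 2.00 | 53 | 11 |
| birch | 4.00 | 47 | 14 |
| birch | 6.00 | 48 | 11 |
| birch | 8.00 | 53 | 9 |
| birch | 10.0 | 51 | 12 |

(readings scatter by 2 percentage points)

1. all flasks from highest to lowest share of target in all that became target or side product A or side product B or uncatalysed product, at 15 h (teal / red / green / amber / violet)
2. the share of target in all that became target or side product A or side product B or uncatalysed product of the flask you put first, at 15 h
3. the share of target in all that became target or side product A or side product B or uncatalysed product of the flask you put last, at 15 h

- a species is counted by the substrate in it: one side product B counts as two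

The birch run stands level, with target at 53% at 2.00 h and 51% at 10.0 h, a drift inside the scatter. So this reckoning takes the products in birch to hold the whole charge, and target as a percentage of the charge to be the asked share. The mean of the birch readings gives 50.4%.

Now the two ends. Suppose target needs free catalyst and the other products do not. At low [free catalyst] the odds of target, a selectivity factor, then rise in proportion to [free catalyst], and at high [free catalyst] the share climbs towards the whole charge. One form joins both ends: share = [free catalyst]/([free catalyst] + level). Birch puts at 374 mM the even-odds level, the [free catalyst] at which target equals the other products together. The form then gives green 44.5% and amber 9.66%. The form rises with [free catalyst], so the order follows the charges: green, violet, teal, red, amber.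

The weak link is the low end. Birch stands at 380 mM and amber at 40 mM, so amber's figure rests on a long stretch of the form. Larch is a low-end run, but at 95 °C. Its target readings from 10.0 h on average 13.0%, which gives a level of 321 mM. With that level the form gives amber 11.1%. Larch stands at another temperature than the flasks asked about, so this reckoning commits to the birch level and keeps the larch figure as a second estimate for amber.

The forecast gives green > violet > teal > red > amber, with top 45% (38% to 51%) and low 11% (6% to 17%). Its low stands above this reckoning's amber figure. On the order it says: “A maximum below 300 mM seems unlikely, so the order is monotonic.”

The flasks run green > violet > teal > red > amber, with green at 45.1% and amber at 10.5%.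

    substrate → side product A (k = 0.00730 /min, Ea = 106 kJ/mol)
    substrate + target → side product B (k = 0.0240 /M/min, Ea = 79.0 kJ/mol)
    substrate → uncatalysed product (k = 0.00720 /min, Ea = 129 kJ/mol)
    substrate + free catalyst → free catalyst + target (k = 0.120 /M/min, Ea = 98.0 kJ/mol)
    free catalyst → spent catalyst (k = 5.20 × 10⁻⁴ /min, Ea = 126 kJ/mol)
    (constants at 110 °C)

Green's substrate stands at 0% at 15.0 h, and its share still reads 45.1% at 150 h. Green's result puts the even-odds level at 365 mM, beside the 374 mM from birch. For a neighbour of green charged with 0.12 M of free catalyst, 374 mM gives a share of 24.3%, and that flask's share comes to 25.6%.

The runs stem from a simulated flask from invented constants; the scatter is artificial.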